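**Retrosynthetic overview**
1. The enone C–C bond of the chalcone is cut by Claisen–Schmidt condensation into an 8-acetylchroman and MOM-protected 4-hydroxybenzaldehyde (ring C comes last). The acetyl group comes from Friedel–Crafts acylation at C8, and the (3R)-carbinol from CBS reduction of a chroman-3-one.
2. The 5-oxygenated 2,2-dimethylchroman-3-one (rings A and B) comes in one pot from 2-(2-hydroxypropan-2-yl)-6,7-dihydro-1-benzofuran-4(5H)-one. Oxidative ring expansion of the five-membered furan ring gives the six-membered pyranone ring B; loss of water and tautomerization then turn the cyclohexanone ring into benzene ring A.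
3. Enabling feature: in ring B the array O1–C2(CH3)2–C3(O)–C4 is the 2,2-dialkylpyran-3-one pattern that a tertiary 2-furyl carbinol gives on oxidative ring expansion. On ring A the oxygens at C5 and C8a are meta, the pattern of a cyclohexane-1,3-dione, so ring A can be carried as a saturated ketone ring, and the one oxygen atom put in by the ring expansion is exactly the oxidation needed to aromatize it.
4. The furan carbinol comes from cyclohexane-1,3-dione and 1-bromo-3-hydroxy-3-methylbutan-2-one (C-alkylation, Paal–Knorr closure).
5. Order of ring formation: carbocycle (bought) → furan ring → ring B by expansion of the furan ring, with aromatization of ring A in the same step → ring C attached.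

Key step: step 3

**Route**

Step 1
Reactants: 1 3-hydroxy-3-methylbutan-2-one
Product: 2 1-bromo-3-hydroxy-3-methylbutan-2-one
Conditions: Br2, MeOH, 0 °C → rt; then H2O
Reagents that add atoms: bromine, BrBr
Why: Acid-catalysed α-bromination of a methyl ketone through its enol; the other α-carbon is quaternary, so only the methyl group can react, and methanol suppresses dibromination.

Step 2
Reactants: 3 cyclohexane-1,3-dione; 2 1-bromo-3-hydroxy-3-methylbutan-2-one
Product: 5 2-(2-hydroxypropan-2-yl)-6,7-dihydro-1-benzofuran-4(5H)-one, via triketone 4 (not isolated)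
Conditions: K2CO3, CHCl3, rt; filter; then 1 M HCl, THF, rt → 40 °C
Reagents that add atoms: none
Why: C-Alkylation of the soft 1,3-dione enolate by the α-bromoketone followed by acid-catalysed Paal–Knorr cyclodehydration of the 1,4-dicarbonyl unit, the standard way to 2-substituted 6,7-dihydrobenzofuran-4(5H)-ones; aqueous acid returns any furfuryl cation to the tertiary alcohol.

Step 3
Reactants: 5 2-(2-hydroxypropan-2-yl)-6,7-dihydro-1-benzofuran-4(5H)-one
Product: 9 5-hydroxy-2,2-dimethyl-2H-chromen-3(4H)-one, via enedione 6 (not isolated), via hemiketal 7 (not isolated), via dienedione 8 (not isolated)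
Conditions: mCPBA (1.0 equiv), CH2Cl2, 0 °C → rt; then TFA, 4 Å MS, rt → 40 °C
Reagents that add atoms: mCPBA (3-chloroperoxybenzoic acid), OOC(=O)c1cccc(Cl)c1
Why: Proposed new method: mCPBA, directed by the tertiary hydroxyl, epoxidizes the C2=C3 bond of the furan and the epoxide collapses with cleavage of the furan O1–C2 bond to enedione 6, whose tertiary hydroxyl adds to a ring carbonyl to give hemiketal 7; up to here this is the Achmatowicz rearrangement, the closest known reaction type, by which the five-membered furan ring becomes the six-membered pyranone ring, not yet shown on a furan fused to a cyclohexanone. TFA then ionizes the hemiketal to the oxocarbenium ion (as in Kishi reductions of Achmatowicz products), loss of the C8 proton gives dienedione 8, and protonation at C4, loss of the C7 proton and enolization of the C5 ketone (the prototropic isoaromatization known for alkylidenecyclohexadienes and cyclohexadienones) should deliver the phenol, so the oxygen atom spent in the ring expansion is also the oxidant that aromatizes the carbocycle, while the furan oxygen leaves as water. The pyran ring closes by 6-exo-trig hemiketalization; the benzene ring is not closed but arises by tautomerization of the existing six-membered carbocycle. No stereocenter is left in the product, the hemiketal center C8a being destroyed again. The step needs the pyran, not a furan or benzofuran, to form and needs one constitution only: the carbinol C–O bond is never broken, the quaternary carbon C2 carries no hydrogen so that no oxidopyrylium ion can form and the cation can lose only the C8 proton, and the two carbonyl groups of the 1,3-dione are equivalent so that attack on either gives the same product. One equivalent of peracid at 0 °C, consumed before the acid is added, should limit Baeyer–Villiger oxidation and oxidation of the phenol.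

Step 4
Reactants: 9 5-hydroxy-2,2-dimethyl-2H-chromen-3(4H)-one
Product: 10 5-methoxy-2,2-dimethyl-2H-chromen-3(4H)-one
Conditions: MeOH, PPh3, DIAD, THF, 0 °C → rt
Reagents that add atoms: methanol, CO
Why: Mitsunobu etherification: only the phenol is acidic enough to be methylated by the methoxyphosphonium ion under these neutral conditions, which avoids the base-mediated C-alkylation at C4 to which this 2-tetralone-like ketone would be prone.

Step 5
Reactants: 10 5-methoxy-2,2-dimethyl-2H-chromen-3(4H)-one
Product: 11 (3R)-5-methoxy-2,2-dimethyl-3,4-dihydro-2H-chromen-3-ol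
Conditions: (S)-Me-CBS oxazaborolidine (10 mol %), BH3·SMe2, THF, −20 °C; then MeOH, aq. NH4Cl
Reagents that add atoms: none
Why: Corey–Bakshi–Shibata reduction: the ketone binds to the oxazaborolidine–borane complex with the quaternary C2 side (large) away from the catalyst and the C4 methylene (small) toward it, so that the (S)-catalyst should deliver hydride to the face giving the (3R)-alcohol, as with tert-alkyl methyl ketones; the stereocenter is set here and no later step activates the C3–O bond.

Step 6
Reactants: 11 (3R)-5-methoxy-2,2-dimethyl-3,4-dihydro-2H-chromen-3-ol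
Product: 12 (3R)-8-acetyl-5-methoxy-2,2-dimethyl-3,4-dihydro-2H-chromen-3-yl acetate
Conditions: Ac2O (3 equiv), Sc(OTf)3 (10 mol %), MeNO2, 50 °C
Reagents that add atoms: acetic anhydride, CC(=O)OC(C)=O
Why: Friedel–Crafts acylation catalysed by the metal triflate, with O-acetylation of the alcohol in the same pot: C8 is para to the methoxy group and ortho to the tied-back ring oxygen, while C6 is shielded by the methoxy methyl group, which the C4 methylene forces toward C6; a catalytic Lewis acid avoids chelation-assisted cleavage of the tertiary aryl ether.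

Step 7
Reactants: 12 (3R)-8-acetyl-5-methoxy-2,2-dimethyl-3,4-dihydro-2H-chromen-3-yl acetate; 13 4-(methoxymethoxy)benzaldehyde
Product: 14 (2E)-1-[(3R)-3-hydroxy-5-methoxy-2,2-dimethyl-3,4-dihydro-2H-chromen-8-yl]-3-[4-(methoxymethoxy)phenyl]prop-2-en-1-one
Conditions: KOH, MeOH–H2O, rt; then 1 M HCl to pH 6
Reagents that add atoms: none
Why: Claisen–Schmidt condensation (aldol addition and E1cB dehydration) gives the (E)-enone under thermodynamic control, hydroxide cleaves the O-acetate in the same operation, and the MOM ether keeps the aldehyde from being deactivated as a phenoxide.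

Step 8
Reactants: 14 (2E)-1-[(3R)-3-hydroxy-5-methoxy-2,2-dimethyl-3,4-dihydro-2H-chromen-8-yl]-3-[4-(methoxymethoxy)phenyl]prop-2-en-1-one
Product: 15 (2E)-1-[(3R)-3-hydroxy-5-methoxy-2,2-dimethyl-3,4-dihydro-2H-chromen-8-yl]-3-(4-hydroxyphenyl)prop-2-en-1-one
Conditions: 3 M HCl, MeOH, 50 °C
Reagents that add atoms: none
Why: Acid-catalysed acetal cleavage of the MOM ether; the chalcone has no free ortho-hydroxyl and cannot close to a flavanone, and the unactivated secondary alcohol and the tertiary aryl ether are stable to dilute acid.

**Compound list**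
1 | 3-hydroxy-3-methylbutan-2-one | CC(=O)C(C)(C)O | starting material
2 | 1-bromo-3-hydroxy-3-methylbutan-2-one | CC(C)(O)C(=O)CBr | intermediate
3 | cyclohexane-1,3-dione | O=C1CCCC(=O)C1 | starting material
4 | 2-(3-hydroxy-3-methyl-2-oxobutyl)cyclohexane-1,3-dione (triketone) | CC(C)(O)C(=O)CC1C(=O)CCCC1=O | intermediate
5 | 2-(2-hydroxypropan-2-yl)-6,7-dihydro-1-benzofuran-4(5H)-one | CC(C)(O)c1cc2c(o1)CCCC2=O | intermediate
6 | 2-(3-hydroxy-3-methyl-2-oxobutylidene)cyclohexane-1,3-dione (enedione) | CC(C)(O)C(=O)C=C1C(=O)CCCC1=O | intermediate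
7 | 8a-hydroxy-2,2-dimethyl-6,7,8,8a-tetrahydro-2H-chromene-3,5-dione (racemic hemiketal) | CC1(C)OC2(O)CCCC(=O)C2=CC1=O | intermediate
8 | 2,2-dimethyl-6,7-dihydro-2H-chromene-3,5-dione (dienedione) | CC1(C)OC2=CCCC(=O)C2=CC1=O | intermediate
9 | 5-hydroxy-2,2-dimethyl-2H-chromen-3(4H)-one | CC1(C)Oc2cccc(O)c2CC1=O | intermediate
10 | 5-methoxy-2,2-dimethyl-2H-chromen-3(4H)-one | COc1cccc2c1CC(=O)C(C)(C)O2 | intermediate
11 | (3R)-5-methoxy-2,2-dimethyl-3,4-dihydro-2H-chromen-3-ol | COc1cccc2c1C[C@@H](O)C(C)(C)O2 | intermediate
12 | (3R)-8-acetyl-5-methoxy-2,2-dimethyl-3,4-dihydro-2H-chromen-3-yl acetate | COc1ccc(C(C)=O)c2c1C[C@@H](OC(C)=O)C(C)(C)O2 | intermediate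
13 | 4-(methoxymethoxy)benzaldehyde | COCOc1ccc(C=O)cc1 | starting material
14 | (2E)-1-[(3R)-3-hydroxy-5-methoxy-2,2-dimethyl-3,4-dihydro-2H-chromen-8-yl]-3-[4-(methoxymethoxy)phenyl]prop-2-en-1-one | COc1ccc(C(=O)/C=C/c2ccc(OCOC)cc2)c2c1C[C@@H](O)C(C)(C)O2 | intermediate
15 | (2E)-1-[(3R)-3-hydroxy-5-methoxy-2,2-dimethyl-3,4-dihydro-2H-chromen-8-yl]-3-(4-hydroxyphenyl)prop-2-en-1-one | COc1ccc(C(=O)/C=C/c2ccc(O)cc2)c2c1C[C@@H](O)C(C)(C)O2 | target

**Count**
Total steps: 8. Longest linear sequence: 8 steps (1 → 2 → 5 → 9 → 10 → 11 → 12 → 14 → 15).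

**Steps most likely to fail**

Step 3 (proposed new method). Oxidation of the acyl-deactivated furan may be slow. The open enedione may also be diverted before the hemiketal ionizes, by conjugate addition or by tautomerization to a resorcinol that closes to a benzofuran. Residual peracid may over-oxidize the electron-rich phenol. The fallback uses known chemistry without a ring expansion; it sets out from 3 and comes back at 11. Condensation of 3 with 3-methylbut-2-enal (pyridine, 110 °C; Knoevenagel condensation and oxa-6π electrocyclization) should give 2,2-dimethyl-7,8-dihydro-2H-chromen-5(6H)-one F1. Dehydrogenation with DDQ (dioxane, reflux) should give 2,2-dimethyl-2H-chromen-5-ol F2, and methylation (MeI, K2CO3, acetone) 5-methoxy-2,2-dimethyl-2H-chromene F3. Jacobsen epoxidation with (R,R)-N,N'-bis(3,5-di-tert-butylsalicylidene)cyclohexane-1,2-diaminomanganese chloride, NaOCl and 4-phenylpyridine N-oxide (CH2Cl2, 0 °C) should give (3R,4R)-3,4-epoxy-5-methoxy-2,2-dimethylchroman F4. LiAlH4 (THF, 0 °C) should open the epoxide at the benzylic carbon C4, the neopentyl carbon C3 being shielded, to give 11, which re-enters at step 6.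

Step 6. Attack at C6 may compete with attack at C8, and the acid may open the pyran ring at the tertiary aryl ether. The fallback sets out from 11 and comes back at 14. Bromination with NBS (MeCN, 0 °C), which is para-selective with respect to the methoxy group and gives separable isomers, should give (3R)-8-bromo-5-methoxy-2,2-dimethyl-3,4-dihydro-2H-chromen-3-ol F5. Stille coupling with tributyl(1-ethoxyvinyl)stannane (Pd(PPh3)4, toluene, 100 °C) should give (3R)-8-(1-ethoxyethenyl)-5-methoxy-2,2-dimethyl-3,4-dihydro-2H-chromen-3-ol F6, and 1 M HCl in THF should hydrolyse the enol ether to (3R)-8-acetyl-5-methoxy-2,2-dimethyl-3,4-dihydro-2H-chromen-3-ol F7. F7 is condensed with 13 under the conditions of step 7 to give 14.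

Step 2. O-Alkylation of the dione may compete with C-alkylation, and the acid may eliminate the tertiary furfuryl hydroxyl during cyclodehydration. The fallback sets out from 3 and comes back at 5. Diazo transfer (4-acetamidobenzenesulfonyl azide, Et3N, MeCN) should give 2-diazocyclohexane-1,3-dione F8. Formal [3+2] cycloaddition of its rhodium carbenoid with commercial 3-methyl-3-(trimethylsilyloxy)but-1-yne (Rh2(OAc)4, fluorobenzene, rt) should give 2-[2-(trimethylsilyloxy)propan-2-yl]-6,7-dihydro-1-benzofuran-4(5H)-one F9 under acid-free conditions. K2CO3 in MeOH removes the silyl group to give 5.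

**Further compounds**
F1 | step 3 | 2,2-dimethyl-7,8-dihydro-2H-chromen-5(6H)-one | CC1(C)C=CC2=C(CCCC2=O)O1
F2 | step 3 | 2,2-dimethyl-2H-chromen-5-ol | CC1(C)C=Cc2c(O)cccc2O1
F3 | step 3 | 5-methoxy-2,2-dimethyl-2H-chromene | COc1cccc2OC(C)(C)C=Cc12
F4 | step 3 | (3R,4R)-3,4-epoxy-5-methoxy-2,2-dimethylchroman | COc1cccc2c1[C@H]3O[C@H]3C(C)(C)O2
F5 | step 6 | (3R)-8-bromo-5-methoxy-2,2-dimethyl-3,4-dihydro-2H-chromen-3-ol | COc1ccc(Br)c2c1C[C@@H](O)C(C)(C)O2
F6 | step 6 | (3R)-8-(1-ethoxyethenyl)-5-methoxy-2,2-dimethyl-3,4-dihydro-2H-chromen-3-ol | COc1ccc(C(=C)OCC)c2c1C[C@@H](O)C(C)(C)O2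
F7 | step 6 | (3R)-8-acetyl-5-methoxy-2,2-dimethyl-3,4-dihydro-2H-chromen-3-ol | COc1ccc(C(C)=O)c2c1C[C@@H](O)C(C)(C)O2
F8 | step 2 | 2-diazocyclohexane-1,3-dione | [N-]=[N+]=C1C(=O)CCCC1=O
F9 | step 2 | 2-[2-(trimethylsilyloxy)propan-2-yl]-6,7-dihydro-1-benzofuran-4(5H)-one | C[Si](C)(C)OC(C)(C)c1cc2c(o1)CCCC2=O
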